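**Plan**
Carbocycle numbering: C1 = ring C=O, C2 = carbon bearing the lactam, C3 = C–OH, C4 = CH, C5 = C–CH3, C6 = C(prenyl)2. The retrosynthesis cuts, in this order: the bond from C2 to the stereogenic lactam carbon, the ring bond C5–C6, the bond C3–C4, and last C2–C3 together with C1–C6.
Enabling feature: C6–C1(O)–C2–C3(O) is a 1,3-dioxygenated four-carbon run ending in a non-stereogenic quaternary carbon. Tied by a temporary C3–C6 bond, this run is a 3-alkoxy-4,4-dialkylcyclobutenone, and C4=C5(CH3) is a propenyl anion. Opening the strained ring gives a hexatriene whose termini are C5 and C6.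
Forward, fragment 1: malonate → diprenylketene → [2+2] with ethoxyacetylene (four-membered ring) → propenyllithium addition, 4π opening and 6π closure (six-membered ring and quaternary carbon).
Helpers: the closure is run one oxidation level low (C4–C5 saturated) with the C1 oxygen masked as an ethyl ether. A Saegusa–Ito oxidation and a vinylogous saponification remove both helpers.
Fragment 2, the lactam ring, comes from a 2-formylbenzoate and ammonia, and the two fragments are joined last. The single (S) stereocentre is set in that last step by a chiral phosphoric acid. The transient C5 centre from the key step is racemic and is erased in step 6.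

Key step: step 5

Assumption: the acid of step 11 is taken as whichever enantiomer leaves the Re face of the iminium carbon open (which one does so must be checked once); vinylogous acids 17 and 23 are drawn in the tautomer of the target SMILES.

**Step 1**
Reactants: 1 diethyl malonate; 2 prenyl bromide (1-bromo-3-methylbut-2-ene)
Product: 3 diethyl 2,2-bis(3-methylbut-2-en-1-yl)propanedioate
Conditions: NaH (2.3 equiv), 2 (2.2 equiv), THF/DMF, 0 °C → rt
Reagents that add atoms: none
Why: Double SN2 C-alkylation of the malonate enolate (malonic ester synthesis) with a reactive allylic bromide builds the future C6 with two identical prenyl groups, so no stereocentre arises.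

**Step 2**
Reactants: 3 diethyl 2,2-bis(3-methylbut-2-en-1-yl)propanedioate
Product: 5 5-methyl-2-(3-methylbut-2-en-1-yl)hex-4-enoic acid, via malonic diacid 4 (not isolated)
Conditions: KOH, EtOH/H2O, reflux; aq. HCl, 0 °C; xylene, reflux
Reagents that add atoms: potassium hydroxide, [K+].[OH-]
Why: Saponification followed by thermal decarboxylation of the geminal diacid (malonic ester synthesis) leaves the α-branched acid, and the isolated trisubstituted alkenes are inert to aqueous base and to short heating.

**Step 3**
Reactants: 5 5-methyl-2-(3-methylbut-2-en-1-yl)hex-4-enoic acid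
Product: 6 5-methyl-2-(3-methylbut-2-en-1-yl)hex-4-enoyl chloride
Conditions: (COCl)2, DMF (cat.), CH2Cl2, 0 °C → rt; concentrated and used crude
Reagents that add atoms: oxalyl chloride, ClC(=O)C(=O)Cl
Why: Acid chloride formation with oxalyl chloride and catalytic DMF runs below room temperature, where the trisubstituted alkenes are not attacked.

**Step 4**
Reactants: 6 5-methyl-2-(3-methylbut-2-en-1-yl)hex-4-enoyl chloride; 7 ethoxyacetylene
Product: 9 3-ethoxy-4,4-bis(3-methylbut-2-en-1-yl)cyclobut-2-en-1-one, via diprenylketene 8 (not isolated)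
Conditions: Et3N, 7 (3 equiv), toluene, sealed tube, 70 °C
Reagents that add atoms: none
Why: Dehydrochlorination gives the hindered, slowly dimerising dialkylketene 8, and in the ketene–alkoxyalkyne [2+2] cycloaddition the nucleophilic terminal carbon of the ynol ether attacks the ketene carbonyl carbon, so only the 3-ethoxy-4,4-dialkyl regioisomer should form.

**Step 5**
Reactants: 9 3-ethoxy-4,4-bis(3-methylbut-2-en-1-yl)cyclobut-2-en-1-one; 10 (E)-1-bromoprop-1-ene
Product: 15 1-ethoxy-5-methyl-6,6-bis(3-methylbut-2-en-1-yl)-3-(trimethylsilyloxy)cyclohexa-1,3-diene (racemic), via (E)-prop-1-enyllithium 11 (not isolated), via lithium cyclobutenoxide 12 (not isolated), via lithium trienolate 13 (not isolated), via lithium cyclohexadienolate 14 (not isolated)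
Conditions: 10, t-BuLi (2 equiv per 10), Et2O, −78 °C; 9 in THF, −78 °C → 40 °C; Me3SiCl/Et3N, −78 → 0 °C; cold NaHCO3 work-up, used without chromatography
Reagents that add atoms: chlorotrimethylsilane, C[Si](C)(C)Cl
Why: The hard alkenyllithium 11 adds 1,2 to the strained carbonyl of vinylogous ester 9, and in alkoxide 12 the ring strain and the oxido donor lower the barrier of the conrotatory 4π opening of the only sp3–sp3 ring bond, C(O−)–C(prenyl)2; the oxido group rotates outward, so the propenyl arm turns inward and trienolate 13 forms with its two vinyl arms cis on the central double bond. A thermal disrotatory 6π electrocyclisation then joins the propenyl terminus (C5) to the C(prenyl)2 terminus (C6), closing the six-membered carbocycle and creating the quaternary carbon in one event, and the exchange of a π bond for a σ bond together with the released four-ring strain makes the sequence irreversible. The closest known reaction type is the two-carbon ring expansion of cyclobutenones and benzocyclobutenones by alkenyllithium addition, oxyanion-accelerated 4π opening and 6π closure. The only new stereocentre, C5, arises racemic because 9 is achiral, needs no control and is erased in step 6, while C6 bears two identical prenyl groups and is not stereogenic. The step needs 1,2- over 1,4-addition (secured by the organolithium and the deactivated alkoxy-bearing β-carbon) and closure faster than hydrogen shifts (secured by the E-propenyl geometry, which keeps the methyl group outward so that only one inward alkyl group must be accommodated, and by the ethoxy and oxido donors that favour the coiled conformer). Me3SiCl traps dienolate 14 on oxygen, which fixes the enol double bond at C3=C4 for the dehydrogenation.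

**Step 6**
Reactants: 15 1-ethoxy-5-methyl-6,6-bis(3-methylbut-2-en-1-yl)-3-(trimethylsilyloxy)cyclohexa-1,3-diene
Product: 16 3-ethoxy-5-methyl-4,4-bis(3-methylbut-2-en-1-yl)cyclohexa-2,5-dien-1-one
Conditions: Pd(OAc)2 (1.1 equiv), MeCN, rt
Reagents that add atoms: none
Why: In the Saegusa–Ito oxidation divalent palladium forms the C4 palladium enolate from the silyl enol ether, and syn β-hydride elimination of C5–H installs C4=C5 and erases the C5 stereocentre, while the quaternary C6 rules out aromatisation.

**Step 7**
Reactants: 16 3-ethoxy-5-methyl-4,4-bis(3-methylbut-2-en-1-yl)cyclohexa-2,5-dien-1-one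
Product: 17 3-hydroxy-5-methyl-6,6-bis(3-methylbut-2-en-1-yl)cyclohexa-2,4-dien-1-one
Conditions: LiOH, dioxane/H2O, 80 °C; 1 M HCl, 0 °C, to pH 3
Reagents that add atoms: lithium hydroxide, [Li+].[OH-]
Why: Addition–elimination of hydroxide at the alkoxy-bearing carbon (vinylogous saponification, as used for hindered vinylogous esters next to quaternary carbons in polyprenylated acylphloroglucinols) is driven by the delocalised vinylogous carboxylate, and basic conditions avoid acid-induced loss or shift of a prenyl group.

**Step 8**
Reactants: 18 methyl 3-methoxy-2-methylbenzoate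
Product: 19 methyl 2-(bromomethyl)-3-methoxybenzoate
Conditions: N-bromosuccinimide (1.05 equiv), 2,2'-azobis(2-methylpropionitrile) (cat.), PhCF3, reflux
Reagents that add atoms: N-bromosuccinimide, O=C1CCC(=O)N1Br
Why: Wohl–Ziegler radical bromination in a non-polar solvent takes the only benzylic C–H position and suppresses ionic ring bromination of the anisole.

**Step 9**
Reactants: 19 methyl 2-(bromomethyl)-3-methoxybenzoate
Product: 20 methyl 2-formyl-3-methoxybenzoate
Conditions: 4-methylmorpholine N-oxide (3 equiv), 4 Å molecular sieves, MeCN, rt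
Reagents that add atoms: 4-methylmorpholine N-oxide, C[N+]1([O-])CCOCC1
Why: In this N-oxide variant of the Kornblum oxidation, O-alkylation of the N-oxide and base-induced elimination of the amine give the aldehyde at room temperature, which avoids thermal lactonisation to the phthalide.

**Step 10**
Reactants: 20 methyl 2-formyl-3-methoxybenzoate
Product: 21 3-hydroxy-4-methoxy-2,3-dihydro-1H-isoindol-1-one (racemic)
Conditions: aq. NH3 (28 %), THF, rt
Reagents that add atoms: ammonia, N
Why: Ammonia adds to the aldehyde and the hemiaminal nitrogen is acylated by the ortho ester (5-exo-trig lactamisation), and the racemic hemiaminal carbon is of no consequence because it is planarised in step 11.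

**Step 11**
Reactants: 17 3-hydroxy-5-methyl-6,6-bis(3-methylbut-2-en-1-yl)cyclohexa-2,4-dien-1-one; 21 3-hydroxy-4-methoxy-2,3-dihydro-1H-isoindol-1-one
Product: 23 (3S)-3-[2-hydroxy-4-methyl-5,5-bis(3-methylbut-2-en-1-yl)-6-oxocyclohexa-1,3-dien-1-yl]-4-methoxy-2,3-dihydro-1H-isoindol-1-one, via cyclic N-acylimine 22 (not isolated)
Conditions: 3,3'-bis(2,4,6-triisopropylphenyl)-1,1'-binaphthalene-2,2'-diyl hydrogen phosphate (10 mol %; the antipode that gives the drawn configuration of 23), 4 Å molecular sieves, CH2Cl2, 0 °C
Reagents that add atoms: none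
Why: In this phosphoric-acid-catalysed asymmetric α-amidoalkylation (Mannich type, 1,3-dicarbonyl enol plus N-acylimine) the acid dehydrates 21, helped by the ortho methoxy donor, to 22 held as its iminium phosphate, and the phosphate binds the iminium N–H and the enol O–H of 17 so that C2, the most nucleophilic carbon of the vinylogous acid, adds to the Re face and sets the (S) centre.

**Compound list**
1 | diethyl malonate | CCOC(=O)CC(=O)OCC | starting material
2 | prenyl bromide (1-bromo-3-methylbut-2-ene) | CC(C)=CCBr | starting material
3 | diethyl 2,2-bis(3-methylbut-2-en-1-yl)propanedioate | CCOC(=O)C(CC=C(C)C)(CC=C(C)C)C(=O)OCC | intermediate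
4 | 2,2-bis(3-methylbut-2-en-1-yl)propanedioic acid | OC(=O)C(CC=C(C)C)(CC=C(C)C)C(=O)O | intermediate
5 | 5-methyl-2-(3-methylbut-2-en-1-yl)hex-4-enoic acid | CC(C)=CCC(CC=C(C)C)C(=O)O | intermediate
6 | 5-methyl-2-(3-methylbut-2-en-1-yl)hex-4-enoyl chloride | CC(C)=CCC(CC=C(C)C)C(=O)Cl | intermediate
7 | ethoxyacetylene | CCOC#C | starting material
8 | bis(3-methylbut-2-en-1-yl)ketene | CC(C)=CCC(CC=C(C)C)=C=O | intermediate
9 | 3-ethoxy-4,4-bis(3-methylbut-2-en-1-yl)cyclobut-2-en-1-one | CCOC1=CC(=O)C1(CC=C(C)C)CC=C(C)C | intermediate
10 | (E)-1-bromoprop-1-ene | C/C=C/Br | starting material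
11 | (E)-prop-1-enyllithium | C/C=C/[Li] | intermediate
12 | lithium 3-ethoxy-4,4-bis(3-methylbut-2-en-1-yl)-1-[(E)-prop-1-enyl]cyclobut-2-en-1-olate (racemic) | [Li+].[O-]C1(/C=C/C)C=C(OCC)C1(CC=C(C)C)CC=C(C)C | intermediate
13 | lithium trienolate, carbon chain cis across the central double bond, E-propenyl end | [Li+].CCOC(=C(CC=C(C)C)CC=C(C)C)/C=C(\C=C\C)[O-] | intermediate
14 | lithium 3-ethoxy-5-methyl-4,4-bis(3-methylbut-2-en-1-yl)cyclohexa-1(6),2-dien-1-olate (racemic) | [Li+].CCOC1=CC([O-])=CC(C)C1(CC=C(C)C)CC=C(C)C | intermediate
15 | 1-ethoxy-5-methyl-6,6-bis(3-methylbut-2-en-1-yl)-3-(trimethylsilyloxy)cyclohexa-1,3-diene (racemic) | CCOC1=CC(O[Si](C)(C)C)=CC(C)C1(CC=C(C)C)CC=C(C)C | intermediate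
16 | 3-ethoxy-5-methyl-4,4-bis(3-methylbut-2-en-1-yl)cyclohexa-2,5-dien-1-one | CCOC1=CC(=O)C=C(C)C1(CC=C(C)C)CC=C(C)C | intermediate
17 | 3-hydroxy-5-methyl-6,6-bis(3-methylbut-2-en-1-yl)cyclohexa-2,4-dien-1-one | CC1=CC(O)=CC(=O)C1(CC=C(C)C)CC=C(C)C | intermediate
18 | methyl 3-methoxy-2-methylbenzoate | COC(=O)c1cccc(OC)c1C | starting material
19 | methyl 2-(bromomethyl)-3-methoxybenzoate | COC(=O)c1cccc(OC)c1CBr | intermediate
20 | methyl 2-formyl-3-methoxybenzoate | COC(=O)c1cccc(OC)c1C=O | intermediate
21 | 3-hydroxy-4-methoxy-2,3-dihydro-1H-isoindol-1-one (racemic) | COc1cccc2c1C(O)NC2=O | intermediate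
22 | 4-methoxy-1H-isoindol-1-one (cyclic N-acylimine, bound to the acid as iminium phosphate) | COc1cccc2c1C=NC2=O | intermediate
23 | (3S)-3-[2-hydroxy-4-methyl-5,5-bis(3-methylbut-2-en-1-yl)-6-oxocyclohexa-1,3-dien-1-yl]-4-methoxy-2,3-dihydro-1H-isoindol-1-one | COc1cccc2c1[C@@H](C1=C(O)C=C(C)C(CC=C(C)C)(CC=C(C)C)C1=O)NC2=O | target

Total step count: 11. Longest linear sequence: 8 (steps 1–7 and 11).

**Steps most likely to fail**

Risk A (step 5). The disrotatory closure must press a fully substituted terminus, with one inward allylic CH2 group, against the propenyl terminus. It may be outrun by an antarafacial 1,7-hydrogen shift from that CH2 group, or the trienolate may be silylated before it has closed. The fallback closes the same bond by a polar instead of a pericyclic event; it sets out from 9 and comes back at 16, so step 6 is skipped.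
- 1-Propynyllithium in THF at −78 °C should give lithium 3-ethoxy-4,4-bis(3-methylbut-2-en-1-yl)-1-(prop-1-yn-1-yl)cyclobut-2-en-1-olate F1.
- On warming, F1 opens to the lithium ynone dienolate F2.
- Aqueous NH4Cl protonates the α-carbon to give 6-ethoxy-10-methyl-7-(3-methylbut-2-en-1-yl)undeca-6,9-dien-2-yn-4-one F3.
- Catalytic [(t-Bu)2(2-biphenylyl)P]Au(NCMe)SbF6 (monovalent gold) in CH2Cl2 activates the alkyne, and the tetrasubstituted enol ether carbon attacks the β-carbon of the ynone in a 6-endo-dig carbocyclisation.
- Loss of the C2 proton and protodeauration should then give 16 at the correct oxidation level.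

Risk B (step 11). Facial selectivity may be poor, a background reaction may be catalysed by the acidic enol itself, and the enantiomeric purity may erode through reversible C–C bond formation. The fallback replaces asymmetric catalysis by racemic synthesis and resolution; it sets out from 17 and 21 and comes back at 23.
- Catalytic p-toluenesulfonic acid in CH2Cl2 at rt should give the racemic amidoalkylation product F4.
- F4 is separated on a chiral stationary phase (amylose tris(3,5-dimethylphenylcarbamate)).
- The unwanted enantiomer is re-equilibrated with the same acid and recycled.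

Risk C (step 7). Hydroxide attack at the hindered alkoxy carbon may be slow. Attack at the methyl-bearing β-carbon followed by retro-aldol ring cleavage may compete, and so may a thermal [3,3] shift of a prenyl group with aromatisation. The fallback removes the ethyl group before the dienone exists; it sets out from 15 and comes back at 17.
- 1 M HCl in THF at rt should hydrolyse both enol ethers at the enone level to 5-methyl-4,4-bis(3-methylbut-2-en-1-yl)cyclohexane-1,3-dione F5.
- Me3SiOTf and Et3N in CH2Cl2 at 0 °C give the 1,3-bis(trimethylsilyloxy)cyclohexa-1,3-diene F6, whose regiochemistry is fixed by the quaternary C6.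
- Pd(OAc)2 in MeCN dehydrogenates C4–C5 to the vinylogous silyl ester F7, which aqueous work-up converts into 17.

**Further compounds**
F1 | step 5 | lithium 3-ethoxy-4,4-bis(3-methylbut-2-en-1-yl)-1-(prop-1-yn-1-yl)cyclobut-2-en-1-olate | [Li+].[O-]C1(C#CC)C=C(OCC)C1(CC=C(C)C)CC=C(C)C
F2 | step 5 | lithium ynone dienolate | [Li+].CCOC(=C(CC=C(C)C)CC=C(C)C)/C=C(\C#CC)[O-]
F3 | step 5 | 6-ethoxy-10-methyl-7-(3-methylbut-2-en-1-yl)undeca-6,9-dien-2-yn-4-one | CC#CC(=O)CC(OCC)=C(CC=C(C)C)CC=C(C)C
F4 | step 11 | racemic amidoalkylation product (racemic 23) | COc1cccc2c1C(C1=C(O)C=C(C)C(CC=C(C)C)(CC=C(C)C)C1=O)NC2=O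
F5 | step 7 | 5-methyl-4,4-bis(3-methylbut-2-en-1-yl)cyclohexane-1,3-dione (racemic) | CC1CC(=O)CC(=O)C1(CC=C(C)C)CC=C(C)C
F6 | step 7 | 5-methyl-6,6-bis(3-methylbut-2-en-1-yl)-1,3-bis(trimethylsilyloxy)cyclohexa-1,3-diene (racemic) | CC1C=C(O[Si](C)(C)C)C=C(O[Si](C)(C)C)C1(CC=C(C)C)CC=C(C)C
F7 | step 7 | 5-methyl-4,4-bis(3-methylbut-2-en-1-yl)-3-(trimethylsilyloxy)cyclohexa-2,5-dien-1-one | CC1=CC(=O)C=C(O[Si](C)(C)C)C1(CC=C(C)C)CC=C(C)C
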